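The upper (guibourtinidol) unit is cut through ring C at O1–C8a and C4–C4a, so ring A is added last, as 3-(benzyloxy)benzyne, to an epoxy alcohol that already carries ring B and the whole epiafzelechin unit. The step exploits the resorcinol pattern of ring A: C8a bears oxygen and C4a lies para to the C7 oxygen. The C2 hydroxyl adds to the aryne carbon remote from OBn. After proton transfer the new aryl ether is a resorcinol diether whose carbon para to OBn opens the C3–C4 trans-epoxide at benzylic C4 in the same flask. This closes ring C and sets C4; C2 and C3 come from a chalcone epoxide.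

Key step: step 10

Remark: (−)-epiafzelechin is taken as a purchasable natural product; atoms are numbered as in flavans (upper unit O1 to C8a, lower unit primed).

Step 1
Reactants: 1 2-bromoresorcinol (2-bromobenzene-1,3-diol)
Product: 2 3-(benzyloxy)-2-bromophenol
Conditions: BnBr (1.0 equiv), K2CO3, acetone, reflux
Reagents that add atoms: benzyl bromide, BrCc1ccccc1
Why: Williamson ether synthesis on one of two equivalent phenols; with one equivalent of benzyl bromide the monoether should be the main product and is separated from diether and recovered 1.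

Step 2
Reactants: 2 3-(benzyloxy)-2-bromophenol
Product: 5 3-(benzyloxy)-2-(trimethylsilyl)phenyl trifluoromethanesulfonate, via silyl ether 3 (not isolated), via lithium 2-silylphenolate 4 (not isolated)
Conditions: HMDS, THF, 70 °C, then evaporation; n-BuLi, THF, −78 °C; Tf2O, −78 °C to rt
Reagents that add atoms: hexamethyldisilazane, C[Si](C)(C)N[Si](C)(C)C; triflic anhydride, O=S(=O)(OS(=O)(=O)C(F)(F)F)C(F)(F)F
Why: O-silylation, then bromine–lithium exchange triggers a retro-Brook 1,3-shift of silicon from oxygen to carbon and the phenolate is O-sulfonylated, the standard route to 2-silylaryl triflate aryne precursors.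

Step 3
Reactants: 6 (−)-epiafzelechin
Product: 7 (2R,3R)-5,7-bis(benzyloxy)-2-[4-(benzyloxy)phenyl]chroman-3-ol
Conditions: BnBr (3.3 equiv), K2CO3, DMF, 0 °C to rt
Reagents that add atoms: benzyl bromide, BrCc1ccccc1
Why: Williamson ether synthesis; carbonate base deprotonates only the three phenols, so the secondary alcohol stays free, and the mild conditions should avoid C-benzylation and epimerisation at C2'.

Step 4
Reactants: 7 (2R,3R)-5,7-bis(benzyloxy)-2-[4-(benzyloxy)phenyl]chroman-3-ol
Product: 8 (2R,3R)-3,5,7-tris(benzyloxy)-2-[4-(benzyloxy)phenyl]chromane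
Conditions: NaH, BnBr, Bu4NI (cat.), THF/DMF, 0 °C to rt
Reagents that add atoms: benzyl bromide, BrCc1ccccc1
Why: Williamson ether synthesis of the sodium alkoxide; no bond at a stereocentre is broken, so the 2,3-cis configuration is kept.

Step 5
Reactants: 8 (2R,3R)-3,5,7-tris(benzyloxy)-2-[4-(benzyloxy)phenyl]chromane
Product: 9 (2R,3R)-3,5,7-tris(benzyloxy)-2-[4-(benzyloxy)phenyl]-8-bromochromane
Conditions: NBS (1.0 equiv), CH2Cl2, −78 °C to 0 °C
Reagents that add atoms: N-bromosuccinimide, O=C1CCC(=O)N1Br
Why: Electrophilic aromatic bromination of the phloroglucinol-type ring, which in 5,7-dialkoxyflavans is directed to C8 rather than C6.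

Step 6
Reactants: 9 (2R,3R)-3,5,7-tris(benzyloxy)-2-[4-(benzyloxy)phenyl]-8-bromochromane
Product: 12 (2R,3R)-3,5,7-tris(benzyloxy)-2-[4-(benzyloxy)phenyl]chromane-8-carbaldehyde, via 8-lithio flavan 10 (not isolated), via lithium hemiaminal alkoxide 11 (not isolated)
Conditions: n-BuLi, THF, −78 °C; DMF, −78 °C to 0 °C; H2O
Reagents that add atoms: N,N-dimethylformamide, CN(C)C=O
Why: Bromine–lithium exchange and formylation of the aryllithium with DMF (Bouveault aldehyde synthesis), the hemiaminal alkoxide releasing the aldehyde on hydrolysis.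

Step 7
Reactants: 12 (2R,3R)-3,5,7-tris(benzyloxy)-2-[4-(benzyloxy)phenyl]chromane-8-carbaldehyde; 13 4'-(benzyloxy)acetophenone
Product: 15 (E)-1-[4-(benzyloxy)phenyl]-3-{(2R,3R)-3,5,7-tris(benzyloxy)-2-[4-(benzyloxy)phenyl]chroman-8-yl}prop-2-en-1-one, via aldol adduct 14 (not isolated)
Conditions: KOH, EtOH/THF, rt to 50 °C
Reagents that add atoms: none
Why: Claisen–Schmidt condensation (crossed aldol, then E1cB dehydration) between a non-enolisable aldehyde and a methyl ketone; the conjugated E-enone is the thermodynamic product.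

Step 8
Reactants: 15 (E)-chalcone
Product: 16 [4-(benzyloxy)phenyl]{(2S,3R)-3-[(2R,3R)-3,5,7-tris(benzyloxy)-2-(4-(benzyloxy)phenyl)chroman-8-yl]oxiran-2-yl}methanone
Conditions: poly-D-leucine, urea–H2O2, DBU, THF, rt
Reagents that add atoms: hydrogen peroxide (used as its urea adduct), OO
Why: Juliá–Colonna epoxidation: conjugate addition of hydroperoxide and ring closure within the helical peptide should give the trans-epoxide with the (2S,3R) configuration under catalyst control (the D-series polymer is chosen because the L-series is known to give (2R,3S)-chalcone oxides), both new stereocentres being set here.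

Step 9
Reactants: 16 (2S,3R)-epoxy ketone
Product: 17 (R)-[4-(benzyloxy)phenyl]{(2R,3R)-3-[(2R,3R)-3,5,7-tris(benzyloxy)-2-(4-(benzyloxy)phenyl)chroman-8-yl]oxiran-2-yl}methanol
Conditions: Zn(BH4)2, Et2O, −40 °C to −20 °C; pH 7 buffer work-up, product used without storage
Reagents that add atoms: none
Why: Chelation-controlled hydride reduction of an α,β-epoxy ketone: zinc bridges the carbonyl and epoxide oxygens and hydride is delivered to the exposed face, which should give the anti (erythro) epoxy alcohol and so set the carbinol centre (future C2) as R; the descriptor change at the neighbouring oxirane carbon is a priority effect only.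

Step 10
Reactants: 17 anti epoxy alcohol; 5 3-(benzyloxy)-2-(trimethylsilyl)phenyl trifluoromethanesulfonate
Product: 20 (2R,3S,4S)-7-(benzyloxy)-2-[4-(benzyloxy)phenyl]-4-{(2R,3R)-3,5,7-tris(benzyloxy)-2-[4-(benzyloxy)phenyl]chroman-8-yl}chroman-3-ol, via 3-(benzyloxy)benzyne 18 (not isolated), via aryl ether 19 (not isolated)
Conditions: 5 (2 equiv), KF, 18-crown-6, THF, −20 °C; after consumption of 5, volatiles removed cold and 1,1,1,3,3,3-hexafluoropropan-2-ol (HFIP)/CH2Cl2 added to the same flask, 0 °C
Reagents that add atoms: none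
Why: Fluoride converts 5 into 3-(benzyloxy)benzyne 18, the free hydroxyl of 17 adds to the aryne carbon remote from the benzyloxy group and the adjacent aryl anion is protonated, so that O1–C8a is formed as in the known O–H insertion of arynes into aliphatic alcohols and 19 is a resorcinol diether. HFIP then activates the epoxide by hydrogen bonding and the ring carbon para to OBn (C4a) attacks benzylic C4, the known Friedel–Crafts epoxy-arene cyclisation of aryl 3-arylglycidyl ethers to trans-4-arylchroman-3-ols. Ring C closes in the 6-endo mode at the epoxide carbon that is benzylic to the trialkoxyaryl ring, the 5-exo alternative at C3 having no cation-stabilising group. C4 is set by anti opening of the trans-epoxide (inversion; an SN1-like opening should converge on the same 3,4-trans product through the chair transition state with all three substituents equatorial), while C2 and C3 are carried over from 17 with their C–O bonds intact. The step needs regioselective O-arylation (secured by the aryne distortion caused by the flanking OBn), reaction at one hydroxyl only (all others are benzyl ethers) and ring closure para rather than ortho to OBn (the ortho carbon lies between two oxygens and is hindered).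

Step 11
Reactants: 20 hexa-O-benzyl dimer
Product: 21 (2R,3S,4S)-2-(4-hydroxyphenyl)-4-[(2R,3R)-3,5,7-trihydroxy-2-(4-hydroxyphenyl)chroman-8-yl]chromane-3,7-diol (guibourtinidol-(4α→8)-epiafzelechin)
Conditions: H2 (1 atm), Pd(OH)2/C, THF/MeOH, rt
Reagents that add atoms: none
Why: Hydrogenolysis of six benzyl ethers; the cyclic benzylic C–O bonds and the C4–C8' bond of flavan dimers are expected to survive these neutral conditions and no stereocentre is touched.

Compound list
1 | 2-bromoresorcinol | Oc1cccc(O)c1Br | starting material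
2 | 3-(benzyloxy)-2-bromophenol | Oc1cccc(OCc2ccccc2)c1Br | intermediate
3 | [3-(benzyloxy)-2-bromophenoxy]trimethylsilane | C[Si](C)(C)Oc1cccc(OCc2ccccc2)c1Br | intermediate (not isolated)
4 | lithium 3-(benzyloxy)-2-(trimethylsilyl)phenolate | [Li+].[O-]c1cccc(OCc2ccccc2)c1[Si](C)(C)C | intermediate (not isolated)
5 | 3-(benzyloxy)-2-(trimethylsilyl)phenyl trifluoromethanesulfonate | C[Si](C)(C)c1c(OCc2ccccc2)cccc1OS(=O)(=O)C(F)(F)F | intermediate
6 | (−)-epiafzelechin, (2R,3R)-2-(4-hydroxyphenyl)chromane-3,5,7-triol | Oc1cc(O)c2c(c1)O[C@H](c1ccc(O)cc1)[C@H](O)C2 | starting material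
7 | (2R,3R)-5,7-bis(benzyloxy)-2-[4-(benzyloxy)phenyl]chroman-3-ol | O(Cc1ccccc1)c1cc(OCc2ccccc2)c2c(c1)O[C@H](c1ccc(OCc3ccccc3)cc1)[C@H](O)C2 | intermediate
8 | (2R,3R)-3,5,7-tris(benzyloxy)-2-[4-(benzyloxy)phenyl]chromane | O(Cc1ccccc1)c1cc(OCc2ccccc2)c2c(c1)O[C@H](c1ccc(OCc3ccccc3)cc1)[C@H](OCc1ccccc1)C2 | intermediate
9 | 8-bromo derivative of 8 | O(Cc1ccccc1)c1cc(OCc2ccccc2)c2c(c1Br)O[C@H](c1ccc(OCc3ccccc3)cc1)[C@H](OCc1ccccc1)C2 | intermediate
10 | 8-lithio derivative of 8 | O(Cc1ccccc1)c1cc(OCc2ccccc2)c2c(c1[Li])O[C@H](c1ccc(OCc3ccccc3)cc1)[C@H](OCc1ccccc1)C2 | intermediate (not isolated)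
11 | lithium (dimethylamino)(flavan-8-yl)methanolate, mixture at the new carbon | O(Cc1ccccc1)c1cc(OCc2ccccc2)c2c(c1C([O-])N(C)C)O[C@H](c1ccc(OCc3ccccc3)cc1)[C@H](OCc1ccccc1)C2.[Li+] | intermediate (not isolated)
12 | (2R,3R)-3,5,7-tris(benzyloxy)-2-[4-(benzyloxy)phenyl]chromane-8-carbaldehyde | O(Cc1ccccc1)c1cc(OCc2ccccc2)c2c(c1C=O)O[C@H](c1ccc(OCc3ccccc3)cc1)[C@H](OCc1ccccc1)C2 | intermediate
13 | 4'-(benzyloxy)acetophenone | CC(=O)c1ccc(OCc2ccccc2)cc1 | starting material
14 | aldol adduct, 3-hydroxy-1-[4-(benzyloxy)phenyl]-3-(flavan-8-yl)propan-1-one, mixture at the carbinol carbon | O(Cc1ccccc1)c1cc(OCc2ccccc2)c2c(c1C(O)CC(=O)c1ccc(OCc3ccccc3)cc1)O[C@H](c1ccc(OCc3ccccc3)cc1)[C@H](OCc1ccccc1)C2 | intermediate (not isolated)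
15 | (E)-1-[4-(benzyloxy)phenyl]-3-{(2R,3R)-3,5,7-tris(benzyloxy)-2-[4-(benzyloxy)phenyl]chroman-8-yl}prop-2-en-1-one | O(Cc1ccccc1)c1cc(OCc2ccccc2)c2c(c1/C=C/C(=O)c1ccc(OCc3ccccc3)cc1)O[C@H](c1ccc(OCc3ccccc3)cc1)[C@H](OCc1ccccc1)C2 | intermediate
16 | (2S,3R)-trans-epoxy ketone (oxiran-2-yl carries the aroyl group, oxiran-3-yl the flavan-8-yl group) | O(Cc1ccccc1)c1cc(OCc2ccccc2)c2c(c1[C@H]4O[C@@H]4C(=O)c1ccc(OCc3ccccc3)cc1)O[C@H](c1ccc(OCc3ccccc3)cc1)[C@H](OCc1ccccc1)C2 | intermediate
17 | anti epoxy alcohol, (R)-carbinol on a (2R,3R)-trans-oxirane | O(Cc1ccccc1)c1cc(OCc2ccccc2)c2c(c1[C@H]4O[C@@H]4[C@H](O)c1ccc(OCc3ccccc3)cc1)O[C@H](c1ccc(OCc3ccccc3)cc1)[C@H](OCc1ccccc1)C2 | intermediate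
18 | 3-(benzyloxy)benzyne | C1#CC(OCc2ccccc2)=CC=C1 | intermediate (not isolated)
19 | 3-(benzyloxy)phenyl ether of 17 at the carbinol oxygen, configuration as in 17 | O(Cc1ccccc1)c1cc(OCc2ccccc2)c2c(c1[C@H]4O[C@@H]4[C@H](Oc1cccc(OCc3ccccc3)c1)c1ccc(OCc3ccccc3)cc1)O[C@H](c1ccc(OCc3ccccc3)cc1)[C@H](OCc1ccccc1)C2 | intermediate (not isolated)
20 | hexa-O-benzyl dimer, (2R,3S,4S)-7-(benzyloxy)-2-[4-(benzyloxy)phenyl]-4-{(2R,3R)-3,5,7-tris(benzyloxy)-2-[4-(benzyloxy)phenyl]chroman-8-yl}chroman-3-ol | O(Cc5ccccc5)c1ccc([C@H]2Oc3cc(OCc5ccccc5)ccc3[C@@H](c3c(OCc5ccccc5)cc(OCc5ccccc5)c4c3O[C@H](c3ccc(OCc5ccccc5)cc3)[C@H](OCc5ccccc5)C4)[C@@H]2O)cc1 | intermediate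
21 | guibourtinidol-(4α→8)-epiafzelechin, (2R,3S,4S)-2-(4-hydroxyphenyl)-4-[(2R,3R)-3,5,7-trihydroxy-2-(4-hydroxyphenyl)chroman-8-yl]chromane-3,7-diol | Oc1ccc([C@H]2Oc3cc(O)ccc3[C@@H](c3c(O)cc(O)c4c3O[C@H](c3ccc(O)cc3)[C@H](O)C4)[C@@H]2O)cc1 | target

Total step count: 11. Longest linear sequence: 9 steps (steps 3 to 11, from 6 to 21); steps 1 and 2 form the second branch.

Steps most likely to fail

Step 10. Insertion of the hindered secondary hydroxyl into the aryne may be slow, so that the aryne is lost to the epoxide oxygen or to the solvent. In the acidic stage the ionised epoxide may undergo a hydride shift (Meinwald-type rearrangement) or close ortho to the benzyloxy group. The fallback makes the two bonds in separate, isolated steps with a different O-arylation. It sets out from 17, whose sodium alkoxide (NaOtBu, toluene, rt) is arylated by ligand coupling at trivalent iodine with [3-(benzyloxy)phenyl](2,4,6-trimethoxyphenyl)iodonium 4-methylbenzenesulfonate F1 (one pot from 1-(benzyloxy)-3-iodobenzene, mCPBA, TsOH and 1,3,5-trimethoxybenzene). This should give aryl ether 19 as an isolated compound. Compound 19 is then cyclised with catalytic FeBr3/AgOTf in CH2Cl2 at low temperature (Friedel–Crafts epoxy-arene cyclisation), and the fallback comes back to the route at 20.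

Step 8. Conjugate addition of hydroperoxide may be slow because the β-carbon of the enone is deactivated by the trialkoxyaryl donor and shielded by two ortho substituents, and the peptide may then control the enone face poorly. The fallback builds the epoxide by C–C bond formation instead of oxidation. It sets out from aldehyde 12, which undergoes an asymmetric Darzens condensation with 2-bromo-1-[4-(benzyloxy)phenyl]ethan-1-one under a cinchona-derived quaternary ammonium phase-transfer catalyst with LiOH in a two-phase ether/water system. The aldolate closes to the trans-epoxy ketone in the same flask, and the two trans diastereomers are separable because the flavan unit is enantiopure. No new isolated compound is formed (F0) and the fallback comes back to the route at 16.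

Step 9. Zinc may assist ionisation of the benzylic C–O bond of the electron-rich epoxide (ring opening or hydride shift), and incomplete chelation would erode the anti selectivity. The fallback sets the carbinol centre before the sensitive epoxide exists. It sets out from chalcone 15, which is reduced at the carbonyl under reagent control (Corey–Bakshi–Shibata reduction, oxazaborolidine enantiomer chosen for the S-carbinol, catecholborane, −78 °C) to (S,E)-1-[4-(benzyloxy)phenyl]-3-{(2R,3R)-3,5,7-tris(benzyloxy)-2-[4-(benzyloxy)phenyl]chroman-8-yl}prop-2-en-1-ol F2. The electron-rich trans-alkene is then epoxidised under catalyst control by Shi epoxidation (D-fructose-derived ketone, KHSO5, K2CO3 buffer, 0 °C), which is known to give (R,R)-epoxides from trans-styrenes and works under non-acidic conditions. The fallback comes back to the route at 17 and bypasses 16.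

Further compounds
F1 | step 10 | [3-(benzyloxy)phenyl](2,4,6-trimethoxyphenyl)iodonium 4-methylbenzenesulfonate | COc1cc(OC)c([I+]c2cccc(OCc3ccccc3)c2)c(OC)c1.Cc1ccc(cc1)S(=O)(=O)[O-]
F0 | step 8 | none | none
F2 | step 9 | (S,E)-1-[4-(benzyloxy)phenyl]-3-{(2R,3R)-3,5,7-tris(benzyloxy)-2-[4-(benzyloxy)phenyl]chroman-8-yl}prop-2-en-1-ol | O(Cc1ccccc1)c1cc(OCc2ccccc2)c2c(c1/C=C/[C@H](O)c1ccc(OCc3ccccc3)cc1)O[C@H](c1ccc(OCc3ccccc3)cc1)[C@H](OCc1ccccc1)C2
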